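**Retrosynthetic overview**
1. Target 13 comes from the (5R)-tetrahydroquinoline 12 by N-oxidation, done last, when no alkene is left.
2. 12 comes from the achiral alkenyl bromide 11 by closing ring B at C5–C6 in a copper-hydride-catalysed enantioselective hydroalkylation. Enabling feature: C5 is a benzylic methine on C4a of the pyridine (ring A) and C6 is the neighbouring ring-B methylene, three carbons out from C8a, so an aryl-conjugated C4a–CH=CH alkene directs copper to C5 and a bromide on C6 lies in 6-exo reach.
3. 11 comes from bromo alcohol 7 and the (E)-alkenyl boronate 9 (Suzuki–Miyaura coupling, then Appel bromination).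
4. 7 comes from 5-bromo-3,4-dimethoxy-2-methylpyridine 4 by Minisci alkylation of its only ring C–H, then ester reduction; 4 comes from the commercial pyridone 1.
5. Ring order: ring A is bought; ring B is the only ring formed, in the key step.

Key step: step 9

Assumption: (R)-DTBM-SEGPHOS is taken to give the (5R) product, by analogy with the usual sense of induction of this ligand in copper hydride additions to β-alkyl styrenes (the (S)-ligand is used if the sense proves opposite); 1, 5 and 8 are taken as commercial.

**Step 1**
Reactants: 1 3-methoxy-2-methylpyridin-4(1H)-one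
Product: 2 5-bromo-3-methoxy-2-methylpyridin-4(1H)-one
Conditions: NBS (1.05 equiv), DMF, 0 °C to rt, dark
Reagents that add atoms: N-bromosuccinimide, O=C1CCC(=O)N1Br
Why: Electrophilic aromatic bromination: position 5 of the pyridone is the only unsubstituted carbon α to the carbonyl of the vinylogous amide, so bromine should enter there and not at position 6.

**Step 2**
Reactants: 2 5-bromo-3-methoxy-2-methylpyridin-4(1H)-one
Product: 3 5-bromo-4-chloro-3-methoxy-2-methylpyridine
Conditions: POCl3 (neat), 100 °C; aq. NaHCO3 work-up
Reagents that add atoms: phosphoryl chloride, O=P(Cl)(Cl)Cl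
Why: Deoxychlorination of a 4-pyridone (O-phosphorylation, then addition–elimination of chloride at position 4), a standard reaction that should leave the C–Br bond and the methyl ether untouched.

**Step 3**
Reactants: 3 5-bromo-4-chloro-3-methoxy-2-methylpyridine
Product: 4 5-bromo-3,4-dimethoxy-2-methylpyridine
Conditions: NaOMe (3 equiv), MeOH/DMSO, 70 °C
Reagents that add atoms: sodium methoxide, C[O-].[Na+]
Why: Nucleophilic aromatic substitution by addition–elimination: the chloride para to the ring nitrogen is activated and the β-bromide is not, so methoxide should replace chlorine only.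

**Step 4**
Reactants: 4 5-bromo-3,4-dimethoxy-2-methylpyridine; 5 4-methoxy-4-oxobutanoic acid
Product: 6 methyl 3-(3-bromo-4,5-dimethoxy-6-methylpyridin-2-yl)propanoate
Conditions: 5 (3 equiv), AgNO3 (20 mol %), (NH4)2S2O8 (2.5 equiv), TFA (1.2 equiv), CH2Cl2/H2O (1:1), 40 °C
Reagents that add atoms: none
Why: Minisci reaction: silver-mediated oxidative decarboxylation of 5 gives the nucleophilic 2-(methoxycarbonyl)ethyl radical, which should add to the protonated pyridine at its only unsubstituted carbon (α to nitrogen), and persulfate rearomatises the adduct.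

**Step 5**
Reactants: 6 methyl 3-(3-bromo-4,5-dimethoxy-6-methylpyridin-2-yl)propanoate
Product: 7 3-(3-bromo-4,5-dimethoxy-6-methylpyridin-2-yl)propan-1-ol
Conditions: LiBH4 (2 equiv), THF/MeOH, 0 °C to rt
Reagents that add atoms: none
Why: Hydride reduction of the ester to the primary alcohol with LiBH4, a reagent that should spare the aryl bromide and the pyridine ring.

**Step 6**
Reactants: 8 6-phenylhex-1-yne
Product: 9 4,4,5,5-tetramethyl-2-[(E)-6-phenylhex-1-enyl]-1,3,2-dioxaborolane
Conditions: HBpin (1.1 equiv), Cp2Zr(H)Cl (5 mol %), Et3N (10 mol %), neat, 60 °C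
Reagents that add atoms: pinacolborane, CC1(C)OBOC1(C)C
Why: Zirconium-catalysed hydroboration of a terminal alkyne: syn addition with boron on the terminal carbon should give the E alkenyl boronate only.

**Step 7**
Reactants: 7 3-(3-bromo-4,5-dimethoxy-6-methylpyridin-2-yl)propan-1-ol; 9 4,4,5,5-tetramethyl-2-[(E)-6-phenylhex-1-enyl]-1,3,2-dioxaborolane
Product: 10 3-[4,5-dimethoxy-6-methyl-3-[(E)-6-phenylhex-1-enyl]pyridin-2-yl]propan-1-ol
Conditions: Pd(OAc)2 (3 mol %), SPhos (6 mol %), K3PO4 (3 equiv), toluene/H2O (10:1), 80 °C
Reagents that add atoms: none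
Why: Suzuki–Miyaura coupling, which keeps the alkene geometry; the bulky electron-rich biarylphosphine is chosen for the di-ortho-substituted heteroaryl bromide, and the free alcohol is tolerated.

**Step 8**
Reactants: 10 3-[4,5-dimethoxy-6-methyl-3-[(E)-6-phenylhex-1-enyl]pyridin-2-yl]propan-1-ol
Product: 11 2-(3-bromopropyl)-4,5-dimethoxy-6-methyl-3-[(E)-6-phenylhex-1-enyl]pyridine
Conditions: CBr4 (1.3 equiv), PPh3 (1.3 equiv), CH2Cl2, 0 °C; cold silica plug, used at once
Reagents that add atoms: carbon tetrabromide, BrC(Br)(Br)Br
Why: Appel reaction: the primary alcohol is converted into the bromide under neutral, cold conditions that should leave the alkene and the ethers alone, and the bromide is used at once so that slow self-alkylation of the free pyridine base has no time to occur.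

**Step 9**
Reactants: 11 2-(3-bromopropyl)-4,5-dimethoxy-6-methyl-3-[(E)-6-phenylhex-1-enyl]pyridine
Product: 12 (5R)-3,4-dimethoxy-2-methyl-5-(5-phenylpentyl)-5,6,7,8-tetrahydroquinoline
Conditions: Cu(OAc)2 (5 mol %), (R)-DTBM-SEGPHOS (5.5 mol %), (MeO)2MeSiH (2 equiv), LiOMe (2 equiv), THF, rt
Reagents that add atoms: none
Why: The bisphosphine-ligated monovalent copper hydride, made in the flask from Cu(OAc)2 and the silane, adds syn across the aryl-conjugated alkene with copper on the benzylic carbon C5, and this alkylcopper displaces the primary bromide at C6 in an intramolecular SN2 step, after which LiOMe and the silane return the copper bromide to the hydride. The closest known reaction type is the copper-hydride-catalysed enantioselective intramolecular hydroalkylation of styrenes that carry a tethered alkyl bromide, which gives indanes and six-membered heterocycles. Ring B closes in the 6-exo-tet mode. The C5 stereocentre is set under catalyst control in the hydrocupration, where the (R)-DTBM-SEGPHOS pocket selects one face of the alkene, and it is carried into 12 because the C–C bond forms with retention at the copper-bearing carbon. The step needs copper at C5 and not at the neighbouring alkene carbon, which aryl conjugation secures, one alkene geometry, which step 6 secures, and C-alkylation ahead of N-alkylation, which the substrate secures because its ring nitrogen is flanked on both sides and could only close a strained five-membered ring.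

**Step 10**
Reactants: 12 (5R)-3,4-dimethoxy-2-methyl-5-(5-phenylpentyl)-5,6,7,8-tetrahydroquinoline
Product: 13 (5R)-3,4-dimethoxy-2-methyl-5-(5-phenylpentyl)-5,6,7,8-tetrahydroquinoline 1-oxide
Conditions: mCPBA (1.1 equiv), CH2Cl2, 0 °C to rt
Reagents that add atoms: 3-chloroperoxybenzoic acid, O=C(OO)c1cccc(Cl)c1
Why: N-oxidation of an electron-rich pyridine by a peracid (oxygen transfer to the nitrogen lone pair), with no alkene left to compete and the C5 stereocentre not involved.

**Compound list**
1 | 3-methoxy-2-methylpyridin-4(1H)-one | Cc1[nH]ccc(=O)c1OC | starting material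
2 | 5-bromo-3-methoxy-2-methylpyridin-4(1H)-one | Cc1[nH]cc(Br)c(=O)c1OC | intermediate
3 | 5-bromo-4-chloro-3-methoxy-2-methylpyridine | Cc1ncc(Br)c(Cl)c1OC | intermediate
4 | 5-bromo-3,4-dimethoxy-2-methylpyridine | Cc1ncc(Br)c(OC)c1OC | intermediate
5 | 4-methoxy-4-oxobutanoic acid | COC(=O)CCC(=O)O | starting material
6 | methyl 3-(3-bromo-4,5-dimethoxy-6-methylpyridin-2-yl)propanoate | COC(=O)CCc1nc(C)c(OC)c(OC)c1Br | intermediate
7 | 3-(3-bromo-4,5-dimethoxy-6-methylpyridin-2-yl)propan-1-ol | OCCCc1nc(C)c(OC)c(OC)c1Br | intermediate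
8 | 6-phenylhex-1-yne | C#CCCCCc1ccccc1 | starting material
9 | 4,4,5,5-tetramethyl-2-[(E)-6-phenylhex-1-enyl]-1,3,2-dioxaborolane | CC1(C)OB(/C=C/CCCCc2ccccc2)OC1(C)C | intermediate
10 | 3-[4,5-dimethoxy-6-methyl-3-[(E)-6-phenylhex-1-enyl]pyridin-2-yl]propan-1-ol | OCCCc1nc(C)c(OC)c(OC)c1/C=C/CCCCc1ccccc1 | intermediate
11 | 2-(3-bromopropyl)-4,5-dimethoxy-6-methyl-3-[(E)-6-phenylhex-1-enyl]pyridine | BrCCCc1nc(C)c(OC)c(OC)c1/C=C/CCCCc1ccccc1 | intermediate
12 | (5R)-3,4-dimethoxy-2-methyl-5-(5-phenylpentyl)-5,6,7,8-tetrahydroquinoline | COc1c(OC)c(C)nc2c1[C@H](CCCCCc1ccccc1)CCC2 | intermediate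
13 | (5R)-3,4-dimethoxy-2-methyl-5-(5-phenylpentyl)-5,6,7,8-tetrahydroquinoline 1-oxide | COc1c(OC)c(C)[n+]([O-])c2c1[C@H](CCCCCc1ccccc1)CCC2 | target

**Step count**
Total steps: 10. Longest linear sequence: 9 steps (steps 1–5 and 7–10, from 1 to 13).

**Steps most likely to fail**

Step 9. What may go wrong: hydrocupration of the hindered, di-ortho-substituted aryl alkene may be slow, so that intramolecular N-alkylation of the pyridine by the bromopropyl arm, or plain reduction of the alkene, competes. Fallback, from 7 back to 13: the ring closure is moved to the N-oxide level, where the ring nitrogen has no lone pair; this changes the precursor and the order of events, not only the conditions. mCPBA (CH2Cl2, 0 °C) should oxidise 7, which carries no alkene yet, to 3-(3-bromo-4,5-dimethoxy-6-methyl-1-oxidopyridin-1-ium-2-yl)propan-1-ol F1. Suzuki–Miyaura coupling of F1 with 9 under the conditions of step 7 should give 3-[4,5-dimethoxy-6-methyl-1-oxido-3-[(E)-6-phenylhex-1-enyl]pyridin-1-ium-2-yl]propan-1-ol F2. Appel bromination as in step 8 should give 2-(3-bromopropyl)-4,5-dimethoxy-6-methyl-3-[(E)-6-phenylhex-1-enyl]pyridine 1-oxide F3. The copper hydride cyclisation of step 9, applied to F3, should then give 13 directly, and step 10 falls away. Both α-positions of the N-oxide are substituted, which should leave it a spectator towards the benzylic copper species.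

Step 4. What may go wrong: the electron-rich, doubly methoxylated pyridinium may capture the alkyl radical only slowly, so that radical dimerisation and oxidative degradation under persulfate take over. Fallback, from 4 back to 7: a polar addition replaces the radical one. mCPBA should convert 4 into 5-bromo-3,4-dimethoxy-2-methylpyridine 1-oxide F4. (2-(1,3-Dioxan-2-yl)ethyl)magnesium bromide (commercial solution, THF, rt) should add at the only unsubstituted α-carbon to give the racemic adduct 3-bromo-2-[2-(1,3-dioxan-2-yl)ethyl]-4,5-dimethoxy-6-methyl-2H-pyridin-1-ol F5, which is not isolated. Ac2O at 120 °C should rearomatise it, with loss of acetic acid, to 3-bromo-2-[2-(1,3-dioxan-2-yl)ethyl]-4,5-dimethoxy-6-methylpyridine F6. Aqueous HCl in THF should unmask 3-(3-bromo-4,5-dimethoxy-6-methylpyridin-2-yl)propanal F7, and NaBH4 in MeOH should reduce it to 7.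

Step 7. What may go wrong: transmetalation at the di-ortho-substituted position may be slow, so that protodeboronation of 9 and loss of E purity compete. Fallback, from 7 back to 10: the alkene is built by metathesis instead. Coupling of 7 with potassium vinyltrifluoroborate (Pd(dppf)Cl2, K2CO3, THF/H2O, 70 °C), a small and robust partner, should give 3-(3-ethenyl-4,5-dimethoxy-6-methylpyridin-2-yl)propan-1-ol F8. Cross-metathesis of F8 with an excess of 6-phenylhex-1-ene (second-generation Hoveyda–Grubbs catalyst, CH2Cl2, 40 °C) should give 10 as the E isomer, with loss of ethylene.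

**Further compounds**
F1 | step 9 | 3-(3-bromo-4,5-dimethoxy-6-methyl-1-oxidopyridin-1-ium-2-yl)propan-1-ol | OCCCc1c(Br)c(OC)c(OC)c(C)[n+]1[O-]
F2 | step 9 | 3-[4,5-dimethoxy-6-methyl-1-oxido-3-[(E)-6-phenylhex-1-enyl]pyridin-1-ium-2-yl]propan-1-ol | OCCCc1c(/C=C/CCCCc2ccccc2)c(OC)c(OC)c(C)[n+]1[O-]
F3 | step 9 | 2-(3-bromopropyl)-4,5-dimethoxy-6-methyl-3-[(E)-6-phenylhex-1-enyl]pyridine 1-oxide | BrCCCc1c(/C=C/CCCCc2ccccc2)c(OC)c(OC)c(C)[n+]1[O-]
F4 | step 4 | 5-bromo-3,4-dimethoxy-2-methylpyridine 1-oxide | Cc1c(OC)c(OC)c(Br)c[n+]1[O-]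
F5 | step 4 | 3-bromo-2-[2-(1,3-dioxan-2-yl)ethyl]-4,5-dimethoxy-6-methyl-2H-pyridin-1-ol (racemic) | ON1C(C)=C(OC)C(OC)=C(Br)C1CCC1OCCCO1
F6 | step 4 | 3-bromo-2-[2-(1,3-dioxan-2-yl)ethyl]-4,5-dimethoxy-6-methylpyridine | Cc1nc(CCC2OCCCO2)c(Br)c(OC)c1OC
F7 | step 4 | 3-(3-bromo-4,5-dimethoxy-6-methylpyridin-2-yl)propanal | Cc1nc(CCC=O)c(Br)c(OC)c1OC
F8 | step 7 | 3-(3-ethenyl-4,5-dimethoxy-6-methylpyridin-2-yl)propan-1-ol | OCCCc1nc(C)c(OC)c(OC)c1C=C
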